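**Retrosynthetic overview**

1. Late stage: the C8 exocyclic methylene comes from a C8 ketone, the butenolide is joined at C12–C13 by B-alkyl Suzuki coupling of a C9 vinyl group, the C19 acetate comes from a C4 ester, and the C4 quaternary centre is made by equatorial methylation of that ester.
2. Key disconnection: bonds C3–C4 and C5–C10. Rings A and B are formed together from an acyclic triene by an intramolecular Diels–Alder reaction (diene C10=C1–C2=C3, dienophile C4=C5, tether C6–C9).
3. Enabling feature: ring A has no functional group at C1–C3, so a C1=C2 double bond can be added as a retron and later hydrogenated. C4 carries a carboxyl-level carbon (C19) that activates the dienophile, and C5 and C10 are bridged by the four-carbon chain C6–C9 that becomes ring B.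
4. The triene comes from aldehyde 10 and trienylboronate 7 by an enantioselective anti-allylboration. This sets C9 (and a temporary C8 carbinol), from which C5, C10 and C4 are relayed.
5. Ring order: A and B simultaneously (step 8); the butenolide ring is brought in preformed (step 12).

Key step: step 8

Remark: labdane numbering (C1–C20) is used for positions. The sense of induction in step 6 is assumed to follow the usual model for (R)-TRIP (Re-face attack on the aldehyde); if it proved opposite, the enantiomeric catalyst would be used.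

**Route**

Step 1
Reactants: 1 (E)-3-methylpent-2-en-4-yn-1-ol
Product: 3 (2E,4E)-3-methyl-5-(4,4,5,5-tetramethyl-1,3,2-dioxaborolan-2-yl)penta-2,4-dien-1-ol, via O-boryl dienylboronate 2 (not isolated)
Conditions: pinacolborane (1.05 equiv), CH2Cl2, 0 °C (H2 evolution); then pinacolborane (1.2 equiv), Cp2Zr(H)Cl (5 mol%), Et3N (10 mol%), 40 °C; aqueous pH 7 work-up
Reagents that add atoms: pinacolborane CC1(C)OBOC1(C)C
Why: Zirconium-catalysed syn-hydroboration of the terminal alkyne should place boron on the terminal carbon and give the (E)-alkenylboronate, the hydroxyl being borylated first and freed again on work-up (alkyne hydroboration).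

Step 2
Reactants: 3 (2E,4E)-3-methyl-5-(pinacolboryl)penta-2,4-dien-1-ol
Product: 4 (2E,4E)-3-methyl-5-(4,4,5,5-tetramethyl-1,3,2-dioxaborolan-2-yl)penta-2,4-dienal
Conditions: activated MnO2 (excess), CH2Cl2, 23 °C
Reagents that add atoms: none
Why: Activated MnO2 should oxidise the allylic alcohol selectively to the enal without touching the alkenylboronate or the olefin geometry (allylic oxidation).

Step 3
Reactants: 4 (2E,4E)-3-methyl-5-(pinacolboryl)penta-2,4-dienal
Product: 5 2-[(1E,3E)-3-methylhexa-1,3,5-trien-1-yl]-4,4,5,5-tetramethyl-1,3,2-dioxaborolane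
Conditions: Ph3PCH3Br, KOt-Bu, THF, 0 °C; then 4, −78 → 0 °C
Reagents that add atoms: methyltriphenylphosphonium bromide C[P+](c1ccccc1)(c1ccccc1)c1ccccc1.[Br-]
Why: Wittig methylenation of the unhindered enal with the non-stabilised ylide should extend the chain to the terminal triene without affecting the existing E double bonds.

Step 4
Reactants: 5 2-[(1E,3E)-3-methylhexa-1,3,5-trien-1-yl]pinacolborane
Product: 7 2-[(2E,4E)-4-methylhepta-2,4,6-trien-1-yl]-4,4,5,5-tetramethyl-1,3,2-dioxaborolane, via chloromethyl boronate ate complex 6 (not isolated)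
Conditions: ClCH2I (1.3 equiv), n-BuLi (1.2 equiv, added last), THF, −78 → 23 °C
Reagents that add atoms: chloroiodomethane ClCI
Why: Matteson homologation: chloromethyllithium adds to boron and 1,2-migration of the alkenyl group with loss of chloride inserts one CH2, turning the alkenylboronate into the (E)-allylboronate with retention of olefin geometry.

Step 5
Reactants: 8 pent-4-enal; 9 methyl acrylate
Product: 10 methyl (2E)-6-oxohex-2-enoate
Conditions: second-generation Grubbs catalyst (H2IMes)(PCy3)Cl2Ru=CHPh (2 mol%), 9 (3 equiv), CH2Cl2, 40 °C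
Reagents that add atoms: none
Why: Olefin cross-metathesis of a terminal alkene with an electron-poor acrylate should be selective for the E-enoate, and the aldehyde is tolerated.

Step 6
Reactants: 10 methyl (2E)-6-oxohex-2-enoate; 7 2-[(2E,4E)-4-methylhepta-2,4,6-trien-1-yl]pinacolborane
Product: 12 methyl (2E,6S,7S,8E)-7-ethenyl-6-hydroxy-8-methylundeca-2,8,10-trienoate, via O-boryl adduct 11 (not isolated)
Conditions: (R)-TRIP [(R)-3,3′-bis(2,4,6-triisopropylphenyl)-1,1′-binaphthyl-2,2′-diyl hydrogen phosphate] (5 mol%), 4 Å molecular sieves, toluene, −30 °C; aqueous work-up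
Reagents that add atoms: none
Why: Chiral phosphoric acid-catalysed allylboration through a closed six-membered chair transition state: γ-attack forms C8–C9, the (E)-boronate should give the anti (6S,7S) pair, and the catalyst selects the aldehyde Re face.

Step 7
Reactants: 12 methyl (2E,6S,7S,8E)-7-ethenyl-6-hydroxy-8-methylundeca-2,8,10-trienoate
Product: 13 methyl (2E,6S,7S,8E)-6-[(tert-butyldimethylsilyl)oxy]-7-ethenyl-8-methylundeca-2,8,10-trienoate
Conditions: TBSOTf, 2,6-lutidine, CH2Cl2, −78 → 0 °C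
Reagents that add atoms: tert-butyldimethylsilyl triflate CC(C)(C)[Si](C)(C)OS(=O)(=O)C(F)(F)F
Why: Silylation of the secondary alcohol with the reactive silyl triflate should proceed at low temperature without isomerising the skipped triene (silyl ether protection).

Step 8
Reactants: 13 methyl (2E,6S,7S,8E)-6-[(tert-butyldimethylsilyl)oxy]-7-ethenyl-8-methylundeca-2,8,10-trienoate
Product: 14 methyl (1S,4aR,5S,6S,8aR)-6-[(tert-butyldimethylsilyl)oxy]-5-ethenyl-4a-methyl-1,2,4a,5,6,7,8,8a-octahydronaphthalene-1-carboxylate (trans-fused; labdane C4 ester equatorial, C1=C2 double bond)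
Conditions: EtAlCl2 (1.0 equiv), CH2Cl2, −78 → 23 °C
Reagents that add atoms: none
Why: Lewis-acid-promoted intramolecular Diels–Alder reaction (type 1): the aluminium-complexed (E)-enoate C4=C5 adds suprafacially to the diene C10=C1–C2=C3 in a concerted, asynchronous [4+2] process that forms C5–C10 and C3–C4; the closest known reaction type is the alkylaluminium chloride-promoted cyclisation of (2E,8E)-undeca-2,8,10-trienoates to trans-fused octalins. Ring A closes as the new cyclohexene by the cycloaddition itself (the C3–C4 bond completes it), and ring B closes as the six-membered tether ring through the C5–C10 bond with the C6–C9 chain in a chair. C5 and C10 are set together: the ester-endo, tether-exo transition state and the E diene (tether outside, methyl inside) should place H5 and the C10 methyl anti, giving trans fusion with an axial angular methyl; C4 (ester equatorial, cis to H5) follows from the E dienophile and is re-set in step 9. Facial selectivity is relayed from C9: the chair-like tether carries the vinyl and the C8 silyloxy group equatorial, which puts H9 syn to H5 and anti to the C10 methyl. The step needs endo over exo selectivity and reaction at the hindered, fully substituted diene terminus; the Lewis acid, which also scavenges protons, raises both the endo preference and the rate, and the isolated C9 vinyl group cannot reach the diene.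

Step 9
Reactants: 14 methyl (1S,4aR,5S,6S,8aR)-6-(silyloxy)-5-ethenyl-4a-methyl-octahydronaphthalene-1-carboxylate
Product: 16 methyl (1R,4aR,5S,6S,8aS)-6-[(tert-butyldimethylsilyl)oxy]-5-ethenyl-1,4a-dimethyl-1,2,4a,5,6,7,8,8a-octahydronaphthalene-1-carboxylate, via lithium ester enolate 15 (not isolated)
Conditions: LiN(i-Pr)2 (1.3 equiv), THF, −78 → −20 °C; MeI (5 equiv), DMPU, −78 → 0 °C
Reagents that add atoms: iodomethane CI
Why: Ester enolate alkylation: MeI should attack the exocyclic C4 enolate from the equatorial face, anti to the axial C10 methyl (1,3-diaxial shielding), so the new methyl becomes equatorial and the ester axial (4R).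

Step 10
Reactants: 16 methyl (1R,4aR,5S,6S,8aS)-6-(silyloxy)-5-ethenyl-1,4a-dimethyl-octahydronaphthalene-1-carboxylate
Product: 17 [(1R,4aR,5S,6S,8aS)-6-[(tert-butyldimethylsilyl)oxy]-5-ethenyl-1,4a-dimethyl-1,2,4a,5,6,7,8,8a-octahydronaphthalen-1-yl]methanol
Conditions: LiAlH4, THF, 0 → 50 °C
Reagents that add atoms: none
Why: LiAlH4 should reduce the hindered axial neopentyl ester to the primary alcohol while the silyl ether and the isolated alkenes stay inert (hydride reduction).

Step 11
Reactants: 17 [(1R,4aR,5S,6S,8aS)-6-(silyloxy)-5-ethenyl-1,4a-dimethyl-octahydronaphthalen-1-yl]methanol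
Product: 18 [(1R,4aR,5S,6S,8aS)-6-[(tert-butyldimethylsilyl)oxy]-5-ethenyl-1,4a-dimethyl-1,2,4a,5,6,7,8,8a-octahydronaphthalen-1-yl]methyl acetate
Conditions: Ac2O, pyridine, DMAP (cat.), CH2Cl2, 23 °C
Reagents that add atoms: acetic anhydride CC(=O)OC(C)=O
Why: DMAP-catalysed acylation of the primary neopentyl alcohol (esterification).

Step 12
Reactants: 18 [(1R,4aR,5S,6S,8aS)-6-(silyloxy)-5-ethenyl-1,4a-dimethyl-octahydronaphthalen-1-yl]methyl acetate; 19 4-bromofuran-2(5H)-one
Product: 21 [(1R,4aR,5S,6S,8aS)-6-[(tert-butyldimethylsilyl)oxy]-1,4a-dimethyl-5-[2-(5-oxo-2,5-dihydrofuran-3-yl)ethyl]-1,2,4a,5,6,7,8,8a-octahydronaphthalen-1-yl]methyl acetate, via B-alkyl-9-borabicyclononane 20 (not isolated)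
Conditions: 9-borabicyclo[3.3.1]nonane dimer, THF, 0 → 23 °C; then 19, PdCl2(dppf) (5 mol%), AsPh3, Cs2CO3, DMF/THF/H2O, 23 °C
Reagents that add atoms: none
Why: 9-Borabicyclononane should hydroborate only the monosubstituted vinyl group (anti-Markovnikov; the ring cis-alkene is far slower), and the B-alkyl borane then undergoes B-alkyl Suzuki–Miyaura coupling with the vinylogous acyl bromide.

Step 13
Reactants: 21 [(1R,4aR,5S,6S,8aS)-6-(silyloxy)-1,4a-dimethyl-5-[2-(5-oxo-2,5-dihydrofuran-3-yl)ethyl]-octahydronaphthalen-1-yl]methyl acetate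
Product: 22 [(1R,4aR,5S,6S,8aS)-6-[(tert-butyldimethylsilyl)oxy]-1,4a-dimethyl-5-[2-(5-oxo-2,5-dihydrofuran-3-yl)ethyl]decahydronaphthalen-1-yl]methyl acetate
Conditions: H2 (3 atm), RhCl(PPh3)3 (10 mol%), benzene, 23 °C
Reagents that add atoms: none
Why: Homogeneous hydrogenation with RhCl(PPh3)3 should reduce the cis-disubstituted ring alkene C1=C2 but not the trisubstituted, conjugated butenolide double bond.

Step 14
Reactants: 22 [(1R,4aR,5S,6S,8aS)-6-(silyloxy)-1,4a-dimethyl-5-[2-(5-oxo-2,5-dihydrofuran-3-yl)ethyl]decahydronaphthalen-1-yl]methyl acetate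
Product: 23 [(1R,4aR,5S,6S,8aS)-6-hydroxy-1,4a-dimethyl-5-[2-(5-oxo-2,5-dihydrofuran-3-yl)ethyl]decahydronaphthalen-1-yl]methyl acetate
Conditions: HF·pyridine, pyridine/THF, 0 → 23 °C
Reagents that add atoms: none
Why: Fluoride-mediated desilylation under weakly acidic conditions should spare the acetate and the base-sensitive butenolide.

Step 15
Reactants: 23 [(1R,4aR,5S,6S,8aS)-6-hydroxy-1,4a-dimethyl-5-[2-(5-oxo-2,5-dihydrofuran-3-yl)ethyl]decahydronaphthalen-1-yl]methyl acetate
Product: 24 [(1R,4aR,5S,8aS)-1,4a-dimethyl-6-oxo-5-[2-(5-oxo-2,5-dihydrofuran-3-yl)ethyl]decahydronaphthalen-1-yl]methyl acetate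
Conditions: Dess–Martin periodinane, NaHCO3, CH2Cl2, 23 °C
Reagents that add atoms: none
Why: Dess–Martin oxidation of the secondary alcohol under buffered conditions; C9, now α to the ketone, already carries its side chain in the thermodynamically favoured equatorial position.

Step 16
Reactants: 24 [(1R,4aR,5S,8aS)-1,4a-dimethyl-6-oxo-5-[2-(5-oxo-2,5-dihydrofuran-3-yl)ethyl]decahydronaphthalen-1-yl]methyl acetate
Product: 25 [(1R,4aS,5R,8aS)-1,4a-dimethyl-6-methylidene-5-[2-(5-oxo-2,5-dihydrofuran-3-yl)ethyl]decahydronaphthalen-1-yl]methyl acetate (target)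
Conditions: Zn, CH2Br2, TiCl4, THF/CH2Cl2, 0 → 23 °C
Reagents that add atoms: dibromomethane BrCBr
Why: Takai–Lombardo methylenation is non-basic and chemoselective for ketones over esters and lactones, so the hindered C8 ketone should be methylenated without epimerising C9.

**Compound list**

1 | (E)-3-methylpent-2-en-4-yn-1-ol | OC/C=C(C)/C#C | starting material
2 | 2-{[(2E,4E)-3-methyl-5-(4,4,5,5-tetramethyl-1,3,2-dioxaborolan-2-yl)penta-2,4-dien-1-yl]oxy}-4,4,5,5-tetramethyl-1,3,2-dioxaborolane | CC1(C)OB(OC/C=C(C)/C=C/B2OC(C)(C)C(C)(C)O2)OC1(C)C | intermediate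
3 | (2E,4E)-3-methyl-5-(4,4,5,5-tetramethyl-1,3,2-dioxaborolan-2-yl)penta-2,4-dien-1-ol | OC/C=C(C)/C=C/B1OC(C)(C)C(C)(C)O1 | intermediate
4 | (2E,4E)-3-methyl-5-(4,4,5,5-tetramethyl-1,3,2-dioxaborolan-2-yl)penta-2,4-dienal | O=C/C=C(C)/C=C/B1OC(C)(C)C(C)(C)O1 | intermediate
5 | 2-[(1E,3E)-3-methylhexa-1,3,5-trien-1-yl]-4,4,5,5-tetramethyl-1,3,2-dioxaborolane | C=C/C=C(C)/C=C/B1OC(C)(C)C(C)(C)O1 | intermediate
6 | lithium (chloromethyl)[(1E,3E)-3-methylhexa-1,3,5-trien-1-yl]pinacolatoborate | C=C/C=C(C)/C=C/[B-]1(CCl)OC(C)(C)C(C)(C)O1.[Li+] | intermediate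
7 | 2-[(2E,4E)-4-methylhepta-2,4,6-trien-1-yl]-4,4,5,5-tetramethyl-1,3,2-dioxaborolane | C=C/C=C(C)/C=C/CB1OC(C)(C)C(C)(C)O1 | intermediate
8 | pent-4-enal | C=CCCC=O | starting material
9 | methyl acrylate | C=CC(=O)OC | starting material
10 | methyl (2E)-6-oxohex-2-enoate | COC(=O)/C=C/CCC=O | intermediate
11 | methyl (2E,6S,7S,8E)-7-ethenyl-8-methyl-6-[(4,4,5,5-tetramethyl-1,3,2-dioxaborolan-2-yl)oxy]undeca-2,8,10-trienoate | COC(=O)/C=C/CC[C@H](OB1OC(C)(C)C(C)(C)O1)[C@@H](C=C)/C(C)=C/C=C | intermediate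
12 | methyl (2E,6S,7S,8E)-7-ethenyl-6-hydroxy-8-methylundeca-2,8,10-trienoate | COC(=O)/C=C/CC[C@H](O)[C@@H](C=C)/C(C)=C/C=C | intermediate
13 | methyl (2E,6S,7S,8E)-6-[(tert-butyldimethylsilyl)oxy]-7-ethenyl-8-methylundeca-2,8,10-trienoate | COC(=O)/C=C/CC[C@H](O[Si](C)(C)C(C)(C)C)[C@@H](C=C)/C(C)=C/C=C | intermediate
14 | methyl (1S,4aR,5S,6S,8aR)-6-[(tert-butyldimethylsilyl)oxy]-5-ethenyl-4a-methyl-1,2,4a,5,6,7,8,8a-octahydronaphthalene-1-carboxylate | CC(C)(C)[Si](C)(C)O[C@H]1CC[C@@H]2[C@@H](C(=O)OC)CC=C[C@@]2(C)[C@@H]1C=C | intermediate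
15 | lithium ester enolate of 14 (ketene acetal at labdane C4=C19) | CC(C)(C)[Si](C)(C)O[C@H]1CC[C@@H]2C(=C(OC)O[Li])CC=C[C@@]2(C)[C@@H]1C=C | intermediate
16 | methyl (1R,4aR,5S,6S,8aS)-6-[(tert-butyldimethylsilyl)oxy]-5-ethenyl-1,4a-dimethyl-1,2,4a,5,6,7,8,8a-octahydronaphthalene-1-carboxylate | CC(C)(C)[Si](C)(C)O[C@H]1CC[C@@H]2[C@](C)(C(=O)OC)CC=C[C@@]2(C)[C@@H]1C=C | intermediate
17 | [(1R,4aR,5S,6S,8aS)-6-[(tert-butyldimethylsilyl)oxy]-5-ethenyl-1,4a-dimethyl-1,2,4a,5,6,7,8,8a-octahydronaphthalen-1-yl]methanol | CC(C)(C)[Si](C)(C)O[C@H]1CC[C@@H]2[C@](C)(CO)CC=C[C@@]2(C)[C@@H]1C=C | intermediate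
18 | [(1R,4aR,5S,6S,8aS)-6-[(tert-butyldimethylsilyl)oxy]-5-ethenyl-1,4a-dimethyl-1,2,4a,5,6,7,8,8a-octahydronaphthalen-1-yl]methyl acetate | CC(C)(C)[Si](C)(C)O[C@H]1CC[C@@H]2[C@](C)(COC(C)=O)CC=C[C@@]2(C)[C@@H]1C=C | intermediate
19 | 4-bromofuran-2(5H)-one | BrC1=CC(=O)OC1 | starting material
20 | [(1R,4aR,5S,6S,8aS)-5-[2-(9-borabicyclo[3.3.1]nonan-9-yl)ethyl]-6-[(tert-butyldimethylsilyl)oxy]-1,4a-dimethyl-1,2,4a,5,6,7,8,8a-octahydronaphthalen-1-yl]methyl acetate | CC(C)(C)[Si](C)(C)O[C@H]1CC[C@@H]2[C@](C)(COC(C)=O)CC=C[C@@]2(C)[C@@H]1CCB1C2CCCC1CCC2 | intermediate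
21 | [(1R,4aR,5S,6S,8aS)-6-[(tert-butyldimethylsilyl)oxy]-1,4a-dimethyl-5-[2-(5-oxo-2,5-dihydrofuran-3-yl)ethyl]-1,2,4a,5,6,7,8,8a-octahydronaphthalen-1-yl]methyl acetate | CC(C)(C)[Si](C)(C)O[C@H]1CC[C@@H]2[C@](C)(COC(C)=O)CC=C[C@@]2(C)[C@@H]1CCC1=CC(=O)OC1 | intermediate
22 | [(1R,4aR,5S,6S,8aS)-6-[(tert-butyldimethylsilyl)oxy]-1,4a-dimethyl-5-[2-(5-oxo-2,5-dihydrofuran-3-yl)ethyl]decahydronaphthalen-1-yl]methyl acetate | CC(C)(C)[Si](C)(C)O[C@H]1CC[C@@H]2[C@](C)(COC(C)=O)CCC[C@@]2(C)[C@@H]1CCC1=CC(=O)OC1 | intermediate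
23 | [(1R,4aR,5S,6S,8aS)-6-hydroxy-1,4a-dimethyl-5-[2-(5-oxo-2,5-dihydrofuran-3-yl)ethyl]decahydronaphthalen-1-yl]methyl acetate | O[C@H]1CC[C@@H]2[C@](C)(COC(C)=O)CCC[C@@]2(C)[C@@H]1CCC1=CC(=O)OC1 | intermediate
24 | [(1R,4aR,5S,8aS)-1,4a-dimethyl-6-oxo-5-[2-(5-oxo-2,5-dihydrofuran-3-yl)ethyl]decahydronaphthalen-1-yl]methyl acetate | O=C1CC[C@@H]2[C@](C)(COC(C)=O)CCC[C@@]2(C)[C@@H]1CCC1=CC(=O)OC1 | intermediate
25 | [(1R,4aS,5R,8aS)-1,4a-dimethyl-6-methylidene-5-[2-(5-oxo-2,5-dihydrofuran-3-yl)ethyl]decahydronaphthalen-1-yl]methyl acetate | C=C1CC[C@@H]2[C@](C)(COC(C)=O)CCC[C@@]2(C)[C@@H]1CCC1=CC(=O)OC1 | target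

**Step count and risks**

Total steps: 16. Longest linear sequence: 15 (steps 1–4, then 6–16).

Steps most likely to fail:

Step 8. The fully substituted, methyl-inside diene terminus may react too slowly with the ester-activated dienophile, so that Lewis-acid-induced oligomerisation of the skipped triene or erosion of the endo preference (cis-fused adduct) takes over. The fallback changes the dienophile to an enal and the activation to iminium catalysis. It sets out from 13: reduction with i-Bu2AlH (CH2Cl2, −78 °C) should give (2E,6S,7S,8E)-6-[(tert-butyldimethylsilyl)oxy]-7-ethenyl-8-methylundeca-2,8,10-trien-1-ol F1, and MnO2 oxidation the corresponding trienal F2. Its iminium-activated intramolecular Diels–Alder reaction (dibenzylammonium trifluoroacetate, benzene, 23–50 °C) should give the trans-fused (1S,4aR,5S,6S,8aR)-octahydronaphthalene-1-carbaldehyde F3. Pinnick oxidation (NaClO2, NaH2PO4, 2-methylbut-2-ene) to the carboxylic acid F4 and esterification with Me3SiCHN2/MeOH bring the route back at 14.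

Step 6. Enantio- or regiocontrol may be lost through uncatalysed background allylboration, weak binding of the aliphatic aldehyde to the catalyst, or E/Z scrambling of the trienylboronate by borotropic shift. The fallback replaces catalyst control by reagent control with a tartrate-modified allylboronate. It sets out from 7: transesterification with diethanolamine (Et2O) should give the crystalline diethanolamine complex of the trienylboronic acid F5, and exchange with (S,S)-diisopropyl tartrate (Et2O/brine) the diisopropyl (4S,5S)-tartrate trienylboronate F6. Its uncatalysed reaction with 10 (toluene, 4 Å molecular sieves, −78 °C) should give the anti borate adduct F7, whose hydrolytic work-up brings the route back at 12.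

Step 9. Facial selectivity of the enolate methylation may be poor because ring A is a flattened cyclohexene, or enolisation of the hindered ester may be incomplete. The fallback sets C4 in the cycloaddition through dienophile geometry instead of by alkylation. It sets out from 8: Still–Gennari olefination with methyl 2-[bis(2,2,2-trifluoroethoxy)phosphoryl]propanoate (KN(SiMe3)2, 18-crown-6, THF, −78 °C) should give methyl (2Z)-2-methylhepta-2,6-dienoate F8. Lemieux–Johnson cleavage of its terminal alkene (OsO4 cat., NaIO4, 2,6-lutidine, dioxane/H2O) should give methyl (2Z)-2-methyl-6-oxohex-2-enoate F9. Allylboration with 7 under the conditions of step 6 proceeds through the O-boryl adduct F10 to methyl (2Z,6S,7S,8E)-7-ethenyl-6-hydroxy-2,8-dimethylundeca-2,8,10-trienoate F11, and silylation as in step 7 gives its tert-butyldimethylsilyl ether F12. Thermal intramolecular Diels–Alder reaction of F12 (toluene, BHT, 150 °C) through the tether-exo, ester-exo transition state would place the ester axial and the methyl equatorial at C4 and bring the route back at 16.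

**Further compounds**

F1 | step 8 | (2E,6S,7S,8E)-6-[(tert-butyldimethylsilyl)oxy]-7-ethenyl-8-methylundeca-2,8,10-trien-1-ol | OC/C=C/CC[C@H](O[Si](C)(C)C(C)(C)C)[C@@H](C=C)/C(C)=C/C=C
F2 | step 8 | (2E,6S,7S,8E)-6-[(tert-butyldimethylsilyl)oxy]-7-ethenyl-8-methylundeca-2,8,10-trienal | O=C/C=C/CC[C@H](O[Si](C)(C)C(C)(C)C)[C@@H](C=C)/C(C)=C/C=C
F3 | step 8 | (1S,4aR,5S,6S,8aR)-6-[(tert-butyldimethylsilyl)oxy]-5-ethenyl-4a-methyl-1,2,4a,5,6,7,8,8a-octahydronaphthalene-1-carbaldehyde | CC(C)(C)[Si](C)(C)O[C@H]1CC[C@@H]2[C@@H](C=O)CC=C[C@@]2(C)[C@@H]1C=C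
F4 | step 8 | (1S,4aR,5S,6S,8aR)-6-[(tert-butyldimethylsilyl)oxy]-5-ethenyl-4a-methyl-1,2,4a,5,6,7,8,8a-octahydronaphthalene-1-carboxylic acid | CC(C)(C)[Si](C)(C)O[C@H]1CC[C@@H]2[C@@H](C(=O)O)CC=C[C@@]2(C)[C@@H]1C=C
F5 | step 6 | diethanolamine complex of [(2E,4E)-4-methylhepta-2,4,6-trien-1-yl]boronic acid | C=C/C=C(C)/C=C/C[B-]12OCC[NH+]1CCO2
F6 | step 6 | diisopropyl (4S,5S)-2-[(2E,4E)-4-methylhepta-2,4,6-trien-1-yl]-1,3,2-dioxaborolane-4,5-dicarboxylate | CC(C)OC(=O)[C@H]1OB(C/C=C/C(C)=C/C=C)O[C@@H]1C(=O)OC(C)C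
F7 | step 6 | diisopropyl (4S,5S)-2-{[(2E,6S,7S,8E)-7-ethenyl-1-methoxy-8-methyl-1-oxoundeca-2,8,10-trien-6-yl]oxy}-1,3,2-dioxaborolane-4,5-dicarboxylate | COC(=O)/C=C/CC[C@H](OB1O[C@H](C(=O)OC(C)C)[C@@H](C(=O)OC(C)C)O1)[C@@H](C=C)/C(C)=C/C=C
F8 | step 9 | methyl (2Z)-2-methylhepta-2,6-dienoate | COC(=O)/C(C)=C\CCC=C
F9 | step 9 | methyl (2Z)-2-methyl-6-oxohex-2-enoate | COC(=O)/C(C)=C\CCC=O
F10 | step 9 | methyl (2Z,6S,7S,8E)-7-ethenyl-2,8-dimethyl-6-[(4,4,5,5-tetramethyl-1,3,2-dioxaborolan-2-yl)oxy]undeca-2,8,10-trienoate | COC(=O)/C(C)=C\CC[C@H](OB1OC(C)(C)C(C)(C)O1)[C@@H](C=C)/C(C)=C/C=C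
F11 | step 9 | methyl (2Z,6S,7S,8E)-7-ethenyl-6-hydroxy-2,8-dimethylundeca-2,8,10-trienoate | COC(=O)/C(C)=C\CC[C@H](O)[C@@H](C=C)/C(C)=C/C=C
F12 | step 9 | methyl (2Z,6S,7S,8E)-6-[(tert-butyldimethylsilyl)oxy]-7-ethenyl-2,8-dimethylundeca-2,8,10-trienoate | COC(=O)/C(C)=C\CC[C@H](O[Si](C)(C)C(C)(C)C)[C@@H](C=C)/C(C)=C/C=C
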